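**Strategy**

Ring numbering: C2 carries the acyl chain, C1 and C3 are the enolised dione carbons, C5 is the carbinol carbon. The plan rests on cutting the cyclohexane ring at C5–C6 and C3–C4, into a C6–C1–C2–C3 unit and the C4–C5 unit. The key step exploits the alternating 1,3,5-oxygenation of this ring: C5–O makes C4=C5 a latent enol ether, and C6–C1(O)–C2–C3(O) is a latent 3-alkoxy vinylketene, stored as a four-membered cyclobutenone. One thermal, polarity-matched formal [4+2] union of 3-ethoxycyclobutenone and benzyl vinyl ether forms both bonds and the carbocycle. C2-acylation with a Wittig-derived acid and one global hydrogenation complete the route.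

Key step: step 1

Remark on the chemistry (assumption): C5 is stereogenic in the target SMILES only because C1 is drawn as C=O and C3 as C–OH; proton exchange between the two ring oxygens of the 2-acyl-1,3-dione turns the drawn (S) form into its mirror image, so the compound has no configurationally stable enantiomer, C5 is built without asymmetric induction, and the target is listed with the descriptor of the drawn tautomer.

**Route**

Step 1
Reactants: 1 3-ethoxycyclobut-2-en-1-one; 2 benzyl vinyl ether
Product: 5 (±)-5-(benzyloxy)-3-ethoxycyclohex-2-en-1-one, via vinylketene 3 (not isolated), via vinylcyclobutanone 4 (not isolated)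
Conditions: 2 (4 equiv), PhMe, 110–120 °C, sealed tube, 1 added slowly
Reagents that add atoms: none
Why: Proposed new method: at 110–120 °C cyclobutenone 1 should undergo 4π electrocyclic ring opening to the 3-ethoxy vinylketene 3; the nucleophilic CH2 terminus of enol ether 2 attacks the electrophilic ketene carbon (first new C–C bond) to give an alkoxy-dienolate/O-benzyl oxocarbenium dipole, and the γ-carbon of the dienolate (the former ring CH2 of 1) then adds to the oxocarbenium carbon (second new C–C bond), a stepwise formal [4+2] cycloaddition. The six-membered ring is closed by this second bond in a 6-(enolendo)-exo-trig Mukaiyama-aldol-type mode. Closure at the α-carbon instead gives the [2+2] adduct 4, a donor–acceptor cyclobutane in which the bond between the vinyl-bearing carbon and the benzyloxy-bearing carbon should re-ionise at this temperature, so that the dipole is funnelled to the strain-free, conjugated vinylogous ester 5. The closest known reaction types are the [2+2] cycloaddition of ketenes with enol ethers and the Danheiser benzannulation, in which cyclobutenone-derived vinylketenes take up alkoxyalkynes in a net [4+2] sense. The benzyloxy-bearing carbon is the only new stereocentre and is formed racemic on purpose, since its configuration has no bearing on the target (see remark). The selectivity needed is regiochemical, oxygenated carbon of 2 to the CH2 of 1 and CH2 of 2 to the carbonyl carbon, and it is secured by the matched polarity of the two partners, while closure through oxygen to a pyranone is excluded because the 3-oxygen of 3 is capped as its ethyl ether.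

Step 2
Reactants: 5 (±)-5-(benzyloxy)-3-ethoxycyclohex-2-en-1-one
Product: 6 5-(benzyloxy)cyclohexane-1,3-dione
Conditions: 1 M aq. HCl, THF, 0 °C to rt
Reagents that add atoms: water (O)
Why: Acid hydrolysis of a vinylogous ester (conjugate addition of water and loss of ethanol) is the standard unmasking of 3-alkoxycyclohex-2-enones and should be fast enough at 0 °C to rt to leave the β-benzyloxy group in place; the dione, being the same whichever carbonyl is enolised, no longer carries a defined stereocentre.

Step 3
Reactants: 7 3,4-bis(benzyloxy)benzaldehyde; 8 (7-carboxyheptyl)triphenylphosphonium bromide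
Product: 10 9-[3,4-bis(benzyloxy)phenyl]non-8-enoic acid (Z/E mixture), via phosphonium ylide 9 (not isolated)
Conditions: 8, NaN(SiMe3)2 (2.2 equiv), THF, 0 °C; then 7, 0 °C to rt; 1 M HCl work-up
Reagents that add atoms: none
Why: Wittig olefination of the aryl aldehyde with the non-stabilised carboxylate ylide should give the nine-carbon acid directly, and the alkene geometry is irrelevant because the double bond is saturated in step 5; no stereocentre is formed.

Step 4
Reactants: 6 5-(benzyloxy)cyclohexane-1,3-dione; 10 9-[3,4-bis(benzyloxy)phenyl]non-8-enoic acid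
Product: 12 5-(benzyloxy)-2-{9-[3,4-bis(benzyloxy)phenyl]non-8-enoyl}-3-hydroxycyclohex-2-en-1-one, via enol ester 11 (not isolated)
Conditions: DCC (1.2 equiv), DMAP (0.3 equiv), Et3N (1.2 equiv), CH2Cl2, 0 °C to rt
Reagents that add atoms: none
Why: Steglich-type O-acylation of the dione enol gives enol ester 11, which DMAP should convert by O-to-C acyl transfer (acylpyridinium and dione enolate ion pair) into the chelated 2-acyl-1,3-dione, the thermodynamic sink and the standard outcome of this one-pot C-acylation of cyclohexane-1,3-diones; no stereocentre is set.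

Step 5
Reactants: 12 5-(benzyloxy)-2-{9-[3,4-bis(benzyloxy)phenyl]non-8-enoyl}-3-hydroxycyclohex-2-en-1-one
Product: 13 (5S)-2-[9-(3,4-dihydroxyphenyl)nonanoyl]-3,5-dihydroxycyclohex-2-en-1-one
Conditions: H2 (1 atm), Pd(OH)2/C, EtOAc/MeOH, rt
Reagents that add atoms: none
Why: Catalytic hydrogenation should saturate the styrenyl double bond and hydrogenolyse the two aryl benzyl ethers and the C5 benzyl ether in one neutral operation that spares the enolised β-triketone and avoids the acid or base that would dehydrate the β-hydroxy ketone to the acylresorcinol; C5 keeps its oxygen and, as stated in the remark, needs no configurational control.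

**Compound list**

1 | 3-ethoxycyclobut-2-en-1-one | CCOC1=CC(=O)C1 | starting material
2 | benzyl vinyl ether | C=COCc1ccccc1 | starting material
3 | 3-ethoxybuta-1,3-dien-1-one (vinylketene) | CCOC(=C)C=C=O | intermediate
4 | 3-(benzyloxy)-2-(1-ethoxyethenyl)cyclobutan-1-one (racemic, cis/trans mixture) | CCOC(=C)C1C(=O)CC1OCc1ccccc1 | intermediate
5 | (±)-5-(benzyloxy)-3-ethoxycyclohex-2-en-1-one | CCOC1=CC(=O)CC(OCc2ccccc2)C1 | intermediate
6 | 5-(benzyloxy)cyclohexane-1,3-dione | O=C1CC(=O)CC(OCc2ccccc2)C1 | intermediate
7 | 3,4-bis(benzyloxy)benzaldehyde | O=Cc1ccc(OCc2ccccc2)c(OCc2ccccc2)c1 | starting material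
8 | (7-carboxyheptyl)triphenylphosphonium bromide | OC(=O)CCCCCCC[P+](c1ccccc1)(c1ccccc1)c1ccccc1.[Br-] | starting material
9 | sodium 8-(triphenylphosphoranylidene)octanoate (ylide) | [Na+].[O-]C(=O)CCCCCCC=P(c1ccccc1)(c1ccccc1)c1ccccc1 | intermediate
10 | 9-[3,4-bis(benzyloxy)phenyl]non-8-enoic acid (Z/E mixture) | OC(=O)CCCCCCC=Cc1ccc(OCc2ccccc2)c(OCc2ccccc2)c1 | intermediate
11 | 5-(benzyloxy)-3-oxocyclohex-1-en-1-yl 9-[3,4-bis(benzyloxy)phenyl]non-8-enoate (racemic) | O=C1C=C(OC(=O)CCCCCCC=Cc2ccc(OCc3ccccc3)c(OCc3ccccc3)c2)CC(OCc2ccccc2)C1 | intermediate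
12 | 5-(benzyloxy)-2-{9-[3,4-bis(benzyloxy)phenyl]non-8-enoyl}-3-hydroxycyclohex-2-en-1-one | O=C(CCCCCCC=Cc1ccc(OCc2ccccc2)c(OCc2ccccc2)c1)C1=C(O)CC(OCc2ccccc2)CC1=O | intermediate
13 | (5S)-2-[9-(3,4-dihydroxyphenyl)nonanoyl]-3,5-dihydroxycyclohex-2-en-1-one | O=C(CCCCCCCCc1ccc(O)c(O)c1)C1=C(O)C[C@H](O)CC1=O | target

**Count and risks**

Total step count: 5. Longest linear sequence: 4 steps (steps 1, 2, 4, 5).

Steps most likely to fail:

Step 1 (key step, proposed new method). The dipolar intermediate may stop at the four-membered adduct without reopening, or lose a proton to give an open-chain β-benzyloxy enone. The vinylketene may also dimerise before it is trapped. The fallback uses known chemistry, sets out from acid 10 and rejoins the route at 13; it abandons the annulation and takes the ring from an aromatic precursor. Commercial phloroglucinol is reduced through its triketo tautomer with NaBH4 in aqueous NaOH and acidified cold to give 5-hydroxycyclohexane-1,3-dione F1. F1 is C-acylated with 10 under the conditions of step 4, in which the dione enolate should be acylated ahead of the secondary alcohol, to give 2-{9-[3,4-bis(benzyloxy)phenyl]non-8-enoyl}-3,5-dihydroxycyclohex-2-en-1-one F2. Hydrogenation as in step 5, now needed only for the alkene and the two aryl benzyl ethers, gives 13.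

Step 2. Under aqueous acid the β-benzyloxy ketone may eliminate benzyl alcohol and aromatise to a resorcinol ether faster than the vinylogous ester is hydrolysed. The fallback sets out from 1 and rejoins the route at 6; it changes the enol ether before the annulation so that fluoride, not acid, removes it. Compound 1 is hydrolysed (dilute HCl, rt) to cyclobutane-1,3-dione F3, which is O-silylated (iPr3SiCl, Et3N, CH2Cl2) to 3-[(triisopropylsilyl)oxy]cyclobut-2-en-1-one F4. The annulation of step 1 with 2 should then give 5-(benzyloxy)-3-[(triisopropylsilyl)oxy]cyclohex-2-en-1-one F5. Buffered fluoride (Bu4NF, AcOH, THF, 0 °C) releases 6 without exposure to mineral acid.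

Step 5. The aliphatic C5 benzyl ether may be cleaved much more slowly than the aryl ethers, and the long exposure may bring over-reduction of the enolised triketone or dehydration to the 2-acylresorcinol. The fallback sets out from 1 and rejoins the route at 13; it carries the C5 oxygen as a silyl ether. Compound 1 is combined with commercial tert-butyldimethylsilyl vinyl ether as in step 1 to give 5-[(tert-butyldimethylsilyl)oxy]-3-ethoxycyclohex-2-en-1-one F6. Brief hydrolysis as in step 2 gives 5-[(tert-butyldimethylsilyl)oxy]cyclohexane-1,3-dione F7. Acylation with 10 as in step 4 gives 2-{9-[3,4-bis(benzyloxy)phenyl]non-8-enoyl}-5-[(tert-butyldimethylsilyl)oxy]-3-hydroxycyclohex-2-en-1-one F8. Hydrogenation (H2, Pd/C, EtOAc), needed only for the alkene and the aryl benzyl ethers, gives 5-[(tert-butyldimethylsilyl)oxy]-2-[9-(3,4-dihydroxyphenyl)nonanoyl]-3-hydroxycyclohex-2-en-1-one F9. HF·pyridine in THF/pyridine at 0 °C removes the silyl group to give 13.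

Further compounds
F1 | step 1 | 5-hydroxycyclohexane-1,3-dione | O=C1CC(=O)CC(O)C1
F2 | step 1 | 2-{9-[3,4-bis(benzyloxy)phenyl]non-8-enoyl}-3,5-dihydroxycyclohex-2-en-1-one | O=C(CCCCCCC=Cc1ccc(OCc2ccccc2)c(OCc2ccccc2)c1)C1=C(O)CC(O)CC1=O
F3 | step 2 | cyclobutane-1,3-dione | O=C1CC(=O)C1
F4 | step 2 | 3-[(triisopropylsilyl)oxy]cyclobut-2-en-1-one | CC(C)[Si](OC1=CC(=O)C1)(C(C)C)C(C)C
F5 | step 2 | 5-(benzyloxy)-3-[(triisopropylsilyl)oxy]cyclohex-2-en-1-one (racemic) | CC(C)[Si](OC1=CC(=O)CC(OCc2ccccc2)C1)(C(C)C)C(C)C
F6 | step 5 | 5-[(tert-butyldimethylsilyl)oxy]-3-ethoxycyclohex-2-en-1-one (racemic) | CCOC1=CC(=O)CC(O[Si](C)(C)C(C)(C)C)C1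
F7 | step 5 | 5-[(tert-butyldimethylsilyl)oxy]cyclohexane-1,3-dione | O=C1CC(=O)CC(O[Si](C)(C)C(C)(C)C)C1
F8 | step 5 | 2-{9-[3,4-bis(benzyloxy)phenyl]non-8-enoyl}-5-[(tert-butyldimethylsilyl)oxy]-3-hydroxycyclohex-2-en-1-one | O=C(CCCCCCC=Cc1ccc(OCc2ccccc2)c(OCc2ccccc2)c1)C1=C(O)CC(O[Si](C)(C)C(C)(C)C)CC1=O
F9 | step 5 | 5-[(tert-butyldimethylsilyl)oxy]-2-[9-(3,4-dihydroxyphenyl)nonanoyl]-3-hydroxycyclohex-2-en-1-one | O=C(CCCCCCCCc1ccc(O)c(O)c1)C1=C(O)CC(O[Si](C)(C)C(C)(C)C)CC1=O
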